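## Analysis of the target

Target 24 is a depsidone. Ring A is a pentasubstituted benzene (methyl, one CH, phenol, hydroxymethyl, ether oxygen, ester carbonyl) and ring B is a hexasubstituted benzene. The two are joined by an ester and an ether bridge that close the seven-membered ring C, and ring B is fused to a five-membered γ-hydroxy-γ-lactone, ring D. The only stereocentre is the lactol carbon of ring D (S). Because it is a hemiacetal carbon that can open to an aldehyde-acid, it is configurationally labile and has to stay masked as an acetal until the last operations. Other sensitive groups are the two salicyl-alcohol units (each a phenol next to a hydroxymethyl group, prone to o-quinone methide formation), the aryl ester of ring C and the pseudo-ester character of ring D, both cleaved by hydroxide or alkoxide. The difficulty lies in ring B, which carries six different substituents in a fixed order, in the ether bond between two doubly ortho-substituted carbons, and in the labile stereocentre. The strategy rests on one structural reading. Ring D together with the two ring B carbons it is fused to is a butenolide (lactone carbonyl, α-carbon, β-carbon, oxygenated γ-carbon). The other four ring B carbons (ether carbon, ester-oxygen carbon, hydroxymethyl-bearing carbon, phenol carbon) carry the O, O, C, O pattern of C4, C3, C2 and C1 of a 4-aryloxy-3-oxobutanoate. Ring B can therefore be assembled from four plus two carbons onto a butenolide that already holds the stereocentre, and the crowded ether bond shrinks to an O-alkylation of a phenol.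

## Retrosynthetic reasoning

24 from 23 from 21. The four hydroxyl groups are masked as silyl ethers and the lactol as its acetal with the (S)-1-(4-methoxyphenyl)ethyl group. Fluoride removes the silyl groups last. Before that the auxiliary is cleaved oxidatively at its own benzylic carbon, so the C–O bond at the ring D stereocentre is never broken.

21 from 20 from 19. The ester C–O bond of ring C is cut, not the ether bond. In hydroxy acid 19 the ether bridge already holds the acid and the phenol together, so the forward step is a seven-membered lactonisation. Forming the ether between two hindered aryl carbons at this stage would be much harder.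

19 from 18. The C–C bond of the ring B hydroxymethyl group is cut. In 18 that carbon is the only unsubstituted ring B position and lies between two free phenol oxygens of an acylresorcinol, so a mild base-mediated hydroxymethylation should suffice. After lactonisation the same carbon would be flanked by an acyloxy group and the base-labile aryl ester would be present, so the carbon is added first.

18 from 10 and 16. Two C–C bonds of ring B are cut: ether carbon to lactol-bearing carbon, and phenol carbon to lactone-carbonyl-bearing carbon. The forward reaction must join the aryloxy-bearing carbanion of 10 to the bromine-bearing carbon of 16 and then close ring B by attack of the butenolide α-carbon on the methyl ester. This makes the hexasubstituted ring in one operation with ring D and its configured carbon already in place.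

16 from 14 and 15, 14 from 13, 13 from 11. The acetal C–O bond is cut to the racemic pseudo-chloride 14 and enantiopure alcohol 15. The substitution is not face-selective, but with the auxiliary carbon fixed the two C5 configurations are diastereomeric, so a separation at this three-step stage delivers 16 as a single stereoisomer. 14 comes from lactol 13, and 13 from furan 11 by photo-oxygenation, which puts bromine on the carbon next to the lactol carbon.

10 from 9, 9 from 7 and 8. The aryl–O–CH2 bond is cut, so the hindered ether becomes an alkylation of phenol 7 by chloro ketone 8. Ring A is carried as a benzyl ester and freed to the acid 10 by hydrogenolysis, which leaves the methyl β-keto ester untouched.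

7 from 6, 5, 4, 2 and 1. The hydroxymethyl carbon of ring A is introduced as a formyl group at the carbon between the two phenol oxygens of benzyl ester 2, which is made from acid 1. Selective silylation, reduction and a second silylation give 7 with only the chelated phenol free.

## Alternatives that were turned down

Alternative 1: oxygen insertion into a xanthone. The ester C–O bond of ring C is traced back to the ketone of xanthone A2, and a Baeyer–Villiger oxidation with trifluoroperacetic acid is to give depsidone A1. In its favour, xanthones are reached by robust acylation and ring-closure chemistry, and one oxygen insertion delivers ring C. Against it, the migrating carbon of ring A in A2 has a para hydroxyl and an ortho ether oxygen, while that of ring B has only the ortho ether oxygen and a meta methoxy group. Ring A should therefore migrate preferentially and give the ester the wrong way round. The xanthone carbonyl is a cross-conjugated, poorly electrophilic ketone that needs a strongly acidic peracid, which the free phenol and the acylal of A2 are unlikely to survive. A1 still holds the ring D carbons as an acylal and a chloroacetoxymethyl group. One benzylic alcohol must be unmasked and oxidised to the acid next to two other benzylic esters, an aryl methyl ether must be cleaved, and the lactol then forms racemic. The chosen route is shorter after its key step and arrives with ring D closed and configured.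

Alternative 2: ring A folded from a pyrone. Ring A is cut between its methyl-bearing carbon and the adjacent CH. Pyrone A4 is opened by Mg(OCH2Ph)2 and the freed methyl ketone condenses with the acetyl group to give diaryl ether A3. In its favour, the fold is a classical, mild reaction, and the ether bond is made by addition–elimination on an activated pyrone, which tolerates a hindered phenol as well as the phenol alkylation of the chosen route does. Against it, the effort goes into the easy ring. Ring A is a simple orsellinate available in one step from 1, whereas the hexasubstituted ring B of A4 must be built beforehand by a long linear sequence. A3 also lacks the ring A hydroxymethyl group. It would have to be introduced later at the carbon between the phenol and the ether oxygen, in competition with the free position next to the methyl group. The lactol carbon is present only as a dimethyl acetal, so the stereocentre is not addressed, and six different protecting groups must be removed, several by acid. The chosen route spends its key step on the difficult ring and carries the stereocentre through it.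

Alternative 3: carbonylative closure of ring D. Ring D is cut at the aryl–carbonyl bond, the lactone C–O bond and the lactol C–O bond. Iodo aldehyde A6, alcohol A7 and CO are joined by Pd(OAc)2 and a chiral bisphosphine to give A5. On two points this alternative is stronger than the chosen route. The stereocentre would be set catalytically and late, from a rapidly equilibrating hemiacetal, and the 2-nitrobenzyl group is removed by light, a milder unveiling of the lactol than an oxidant. Against it, zerovalent palladium must insert into an aryl iodide flanked by a silyloxy group and a formyl group in a hexasubstituted ring. The enantio-determining event is the acylation of one hemiacetal enantiomer by an acylpalladium species, for which the substrate offers no controlling element. A7 itself, present in far higher concentration than its hemiacetal, can intercept the acylpalladium to give an open ester. All of this risk would fall on A6, the most advanced intermediate. The chosen route gives up catalytic stereocontrol and loses half of the acetal material at the separation, but in exchange it fixes the configuration by a diastereomer separation on a three-step fragment, and its uncertain step joins two early fragments.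

Key step: step 11

Remark: ring A is entered from orsellinic acid and not from a simple alkyl orsellinate, because the ring A carboxyl must be released by hydrogenolysis next to a methyl β-keto ester; 13 and 14 are racemic at C5.

## Steps

Step 1
Reactants: 1 orsellinic acid (2,4-dihydroxy-6-methylbenzoic acid)
Product: 2 benzyl 2,4-dihydroxy-6-methylbenzoate
Conditions: BnBr (1.05 equiv), KHCO3, DMF, rt
Reagents that add atoms: benzyl bromide, BrCc1ccccc1
Why: SN2 alkylation of the carboxylate; KHCO3 ionises only the carboxylic acid, so the phenols stay free, and the mild temperature avoids the decarboxylation to which β-resorcylic acids are prone.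

Step 2
Reactants: 2 benzyl 2,4-dihydroxy-6-methylbenzoate
Product: 4 benzyl 3-formyl-2,4-dihydroxy-6-methylbenzoate, via chloro(methoxy)methyl arene 3 (not isolated)
Conditions: Cl2CHOMe, TiCl4, CH2Cl2, −10 to 0 °C; then 1 M HCl, 0 °C
Reagents that add atoms: dichloromethyl methyl ether, COC(Cl)Cl; water, O
Why: Rieche formylation; titanium binds the two phenol oxygens and delivers the electrophile to the carbon between them, the usual site of substitution in chelated β-resorcylates, and 3 is hydrolysed to the aldehyde on work-up. The formyl group deactivates the ring against a second substitution.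

Step 3
Reactants: 4 benzyl 3-formyl-2,4-dihydroxy-6-methylbenzoate
Product: 5 benzyl 4-(tert-butyldimethylsilyloxy)-3-formyl-2-hydroxy-6-methylbenzoate
Conditions: TBSCl (1.05 equiv), imidazole, CH2Cl2, 0 °C
Reagents that add atoms: tert-butyldimethylsilyl chloride, CC(C)(C)[Si](C)(C)Cl
Why: O-silylation; the 4-hydroxyl (para to the ester, one ortho neighbour) is more acidic and more accessible than the 2-hydroxyl, which is flanked on both sides and hydrogen-bonded to the benzoate carbonyl.

Step 4
Reactants: 5 benzyl 4-(tert-butyldimethylsilyloxy)-3-formyl-2-hydroxy-6-methylbenzoate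
Product: 6 benzyl 4-(tert-butyldimethylsilyloxy)-2-hydroxy-3-(hydroxymethyl)-6-methylbenzoate
Conditions: NaBH4, THF–MeOH, −20 °C; aq. NH4Cl
Reagents that add atoms: none
Why: borohydride reduction of the aldehyde; the doubly ortho-substituted benzyl ester is not attacked at this temperature. If the aryl silyl group moves to the new alkoxide, step 5 brings either regioisomer to the same product.

Step 5
Reactants: 6 benzyl 4-(tert-butyldimethylsilyloxy)-2-hydroxy-3-(hydroxymethyl)-6-methylbenzoate
Product: 7 benzyl 4-(tert-butyldimethylsilyloxy)-3-[(tert-butyldimethylsilyloxy)methyl]-2-hydroxy-6-methylbenzoate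
Conditions: TBSCl, imidazole, DMF, 0 °C to rt
Reagents that add atoms: tert-butyldimethylsilyl chloride, CC(C)(C)[Si](C)(C)Cl
Why: silylation of the primary alcohol (and of any ring A phenol freed by silyl transfer in step 4); the chelated, doubly flanked 2-hydroxyl is left free for the ether formation.

Step 6
Reactants: 7 benzyl 4-(tert-butyldimethylsilyloxy)-3-[(tert-butyldimethylsilyloxy)methyl]-2-hydroxy-6-methylbenzoate; 8 methyl 4-chloro-3-oxobutanoate
Product: 9 benzyl 4-(tert-butyldimethylsilyloxy)-3-[(tert-butyldimethylsilyloxy)methyl]-2-(4-methoxy-2,4-dioxobutoxy)-6-methylbenzoate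
Conditions: NaH (2.1 equiv), NaI (cat.), THF, 0 °C to rt
Reagents that add atoms: none
Why: Williamson ether synthesis at the chloromethyl ketone carbon; the second equivalent of NaH keeps 8 and then 9 as their sodium enolates, which shields the ketone and suppresses self-condensation. The enolate carbon of 9 cannot reach the hindered benzyl ester.

Step 7
Reactants: 9 benzyl 4-(tert-butyldimethylsilyloxy)-3-[(tert-butyldimethylsilyloxy)methyl]-2-(4-methoxy-2,4-dioxobutoxy)-6-methylbenzoate
Product: 10 4-(tert-butyldimethylsilyloxy)-3-[(tert-butyldimethylsilyloxy)methyl]-2-(4-methoxy-2,4-dioxobutoxy)-6-methylbenzoic acid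
Conditions: H2 (1 atm), 10% Pd/C, EtOAc, rt
Reagents that add atoms: none
Why: hydrogenolysis of the benzyl ester; the β-keto ester, the aryl alkyl ether and the silyl ethers are inert to H2 over Pd/C in a neutral aprotic solvent. The free acid is needed because only a carboxylate is safe next to the carbanion of step 11.

Step 8
Reactants: 11 4-bromofuran-2-carbaldehyde
Product: 13 4-bromo-5-hydroxyfuran-2(5H)-one (racemic), via furan endoperoxide 12 (not isolated)
Conditions: O2, hν (visible), tetraphenylporphyrin (cat.), CH2Cl2–MeOH, −20 °C to rt
Reagents that add atoms: oxygen, O=O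
Why: [4+2] cycloaddition of singlet oxygen across C2 and C5 of the furan gives 12; methanol adds to the formyl group and the adduct fragments with loss of methyl formate. The carbon that carried the aldehyde thus becomes the lactone carbonyl and bromine ends on C4, next to the lactol carbon.

Step 9
Reactants: 13 4-bromo-5-hydroxyfuran-2(5H)-one
Product: 14 4-bromo-5-chlorofuran-2(5H)-one (racemic)
Conditions: SOCl2, DMF (cat.), 50 °C
Reagents that add atoms: thionyl chloride, O=S(Cl)Cl
Why: conversion of the lactol hydroxyl into the pseudo-acid chloride through its chlorosulfite, the standard behaviour of mucohalic-type γ-hydroxybutenolides.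

Step 10
Reactants: 14 4-bromo-5-chlorofuran-2(5H)-one; 15 (S)-1-(4-methoxyphenyl)ethanol
Product: 16 (5S)-4-bromo-5-[(1S)-1-(4-methoxyphenyl)ethoxy]furan-2(5H)-one
Conditions: 2,6-lutidine, CH2Cl2, −20 °C to rt; chromatography
Reagents that add atoms: none
Why: substitution at the acylal carbon through the 2-oxofuranyl oxocarbenium ion; 2,6-lutidine takes up HCl, so the acid-labile benzylic alcohol never meets acid, which rules out direct acid-catalysed acetalisation of 13. Attack on the planar cation is not face-selective, so both C5 configurations arise; with the auxiliary carbon fixed as S they are diastereomeric, and the chromatographic separation keeps only the (5S) acetal 16, which fixes the configuration of the target's only stereocentre (5S, to be confirmed crystallographically on the bromide).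

Step 11
Reactants: 10 4-(tert-butyldimethylsilyloxy)-3-[(tert-butyldimethylsilyloxy)methyl]-2-(4-methoxy-2,4-dioxobutoxy)-6-methylbenzoic acid; 16 (5S)-4-bromo-5-[(1S)-1-(4-methoxyphenyl)ethoxy]furan-2(5H)-one
Product: 18 4-(tert-butyldimethylsilyloxy)-3-[(tert-butyldimethylsilyloxy)methyl]-2-({(3S)-5,7-dihydroxy-3-[(1S)-1-(4-methoxyphenyl)ethoxy]-1-oxo-1,3-dihydroisobenzofuran-4-yl}oxy)-6-methylbenzoic acid, via substituted butenolide 17 (not isolated)
Conditions: LiN(iPr)2 (3.1 equiv), THF, −78 to −30 °C; 16, −78 to 0 °C; aq. citric acid (pH 4), 0 °C
Reagents that add atoms: none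
Why: LiN(iPr)2 removes the carboxyl proton, one C2 proton and one C4 proton of 10, and the aryloxy-bearing C4 carbanion of this trianion adds to C4 of 16, the β-carbon of the unsaturated lactone; the lactone enolate then expels bromide (addition–elimination) to give 17 with the butenolide double bond restored. In 17 the new CH is flanked by the ketone, the aryloxy group and the vinylogous lactone, so proton exchange with the β-keto ester enolate gives an extended enolate whose butenolide α-carbon attacks the methyl ester (Dieckmann condensation, 6-exo-trig); loss of methoxide and two enolisations give the resorcinol ring B of 18 without an oxidant. The closest known reactions are the Michael–Dieckmann benzannulation of ester-bearing carbanions with unsaturated lactones (Staunton–Weinreb annulation), the Claisen-type ring closure of polyketo ester polyanions, and addition–elimination of nucleophiles at C4 of 4-halo-5-alkoxyfuranones. Regiochemistry follows from polarity: the carbanion carbon meets the only electrophilic ring carbon of 16, and the alternative closure of the keto ester carbon onto the lactone carbonyl would need a bridged ring with a bridgehead alkene. No stereocentre is created that survives, since the aryloxy-bearing CH of 17 is flattened on aromatisation, and C5 of 16 is not a reacting centre, so its S configuration passes into 18; this requires the acetal hydrogen to stay in place, which the low temperature and the higher acidity of the new CH in 17 should secure. Ring A is carried as its lithium carboxylate because an ester there would be attacked by the aryloxy carbanion in a five-membered ring closure. Any C5-epimerised material would be a diastereomer of 18 and removable at this stage.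

Step 12
Reactants: 18 the resorcinol acid from step 11
Product: 19 4-(tert-butyldimethylsilyloxy)-3-[(tert-butyldimethylsilyloxy)methyl]-2-({(3S)-5,7-dihydroxy-6-(hydroxymethyl)-3-[(1S)-1-(4-methoxyphenyl)ethoxy]-1-oxo-1,3-dihydroisobenzofuran-4-yl}oxy)-6-methylbenzoic acid
Conditions: aq. CH2O (37%), Et3N, THF, 0 °C to rt; NaH2PO4 buffer
Reagents that add atoms: formaldehyde, C=O
Why: Lederer–Manasse hydroxymethylation; the phenoxide of the acylresorcinol is nucleophilic at the carbon between its two oxygens, the only unsubstituted carbon of ring B, and ring A cannot react because its phenol is silylated. The mild amine base spares the acetal lactone and the aryl silyl ether.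

Step 13
Reactants: 19 the hydroxymethylated resorcinol acid
Product: 20 depsidone acetal with ring C closed (ring A phenol and hydroxymethyl as silyl ethers; ring B phenol and hydroxymethyl free; ring D (S)-acetal with the (1S)-1-(4-methoxyphenyl)ethyl group)
Conditions: DCC, CH2Cl2–THF (2 mM), 0 °C to rt
Reagents that add atoms: none
Why: carbodiimide lactonisation (7-exo-trig attack of the phenol ortho to the ether bridge on the O-acylisourea); the other phenol is meta to the bridge and cannot reach, and the primary alcohol could only close a nine-membered ring. No base is present, so the acetal and the salicyl alcohol are not stressed.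

Step 14
Reactants: 20 the depsidone acetal
Product: 21 depsidone acetal with all four hydroxyl groups as tert-butyldimethylsilyl ethers
Conditions: TBSCl, imidazole, DMF, rt
Reagents that add atoms: tert-butyldimethylsilyl chloride, CC(C)(C)[Si](C)(C)Cl
Why: silylation of the primary alcohol and the remaining ring B phenol, so that no free phenol or salicyl alcohol faces the quinone oxidant of step 15.

Step 15
Reactants: 21 the fully silylated depsidone acetal
Product: 23 tetrakis(silyl)-protected (S)-lactol, via auxiliary hemiketal 22 (not isolated)
Conditions: DDQ, CH2Cl2–aq. NaH2PO4/Na2HPO4 (pH 7), 0 °C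
Reagents that add atoms: none
Why: oxidative cleavage of a 4-methoxybenzyl-type ether; hydride abstraction from the auxiliary's benzylic C–H gives an anisyl-stabilised oxocarbenium ion, water adds to give 22, and this collapses to 4'-methoxyacetophenone and lactol 23. The C–O bond at the ring D carbon is never broken, so the S configuration is retained.

Step 16
Reactants: 23 the silyl-protected lactol
Product: 24 target depsidone CNP0155661.1 with the (S)-lactol in ring D
Conditions: Et3N·3HF, THF, 0 °C to rt
Reagents that add atoms: none
Why: fluoride cleavage of the four Si–O bonds under weakly acidic, non-nucleophilic conditions that leave the aryl ester and the lactol ring closed. Short contact and a cold work-up limit epimerisation of the lactol by ring opening.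

## Compound list

1 | orsellinic acid (2,4-dihydroxy-6-methylbenzoic acid) | Cc1cc(O)cc(O)c1C(=O)O | starting material
2 | benzyl 2,4-dihydroxy-6-methylbenzoate | Cc1cc(O)cc(O)c1C(=O)OCc1ccccc1 | intermediate
3 | benzyl 3-[chloro(methoxy)methyl]-2,4-dihydroxy-6-methylbenzoate (titanium-bound, not isolated) | Cc1cc(O)c(C(Cl)OC)c(O)c1C(=O)OCc1ccccc1 | intermediate
4 | benzyl 3-formyl-2,4-dihydroxy-6-methylbenzoate | Cc1cc(O)c(C=O)c(O)c1C(=O)OCc1ccccc1 | intermediate
5 | benzyl 4-(tert-butyldimethylsilyloxy)-3-formyl-2-hydroxy-6-methylbenzoate | Cc1cc(O[Si](C)(C)C(C)(C)C)c(C=O)c(O)c1C(=O)OCc1ccccc1 | intermediate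
6 | benzyl 4-(tert-butyldimethylsilyloxy)-2-hydroxy-3-(hydroxymethyl)-6-methylbenzoate | Cc1cc(O[Si](C)(C)C(C)(C)C)c(CO)c(O)c1C(=O)OCc1ccccc1 | intermediate
7 | benzyl 4-(tert-butyldimethylsilyloxy)-3-[(tert-butyldimethylsilyloxy)methyl]-2-hydroxy-6-methylbenzoate | Cc1cc(O[Si](C)(C)C(C)(C)C)c(CO[Si](C)(C)C(C)(C)C)c(O)c1C(=O)OCc1ccccc1 | intermediate
8 | methyl 4-chloro-3-oxobutanoate | COC(=O)CC(=O)CCl | starting material
9 | benzyl 4-(tert-butyldimethylsilyloxy)-3-[(tert-butyldimethylsilyloxy)methyl]-2-(4-methoxy-2,4-dioxobutoxy)-6-methylbenzoate | Cc1cc(O[Si](C)(C)C(C)(C)C)c(CO[Si](C)(C)C(C)(C)C)c(OCC(=O)CC(=O)OC)c1C(=O)OCc1ccccc1 | intermediate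
10 | 4-(tert-butyldimethylsilyloxy)-3-[(tert-butyldimethylsilyloxy)methyl]-2-(4-methoxy-2,4-dioxobutoxy)-6-methylbenzoic acid | OC(=O)c1c(C)cc(O[Si](C)(C)C(C)(C)C)c(CO[Si](C)(C)C(C)(C)C)c1OCC(=O)CC(=O)OC | intermediate
11 | 4-bromofuran-2-carbaldehyde | O=Cc1cc(Br)co1 | starting material
12 | 5-bromo-2,3,7-trioxabicyclo[2.2.1]hept-5-ene-1-carbaldehyde (not isolated) | O=CC12C=C(Br)C(OO1)O2 | intermediate
13 | 4-bromo-5-hydroxyfuran-2(5H)-one (racemic) | O=C1C=C(Br)C(O)O1 | intermediate
14 | 4-bromo-5-chlorofuran-2(5H)-one (racemic) | O=C1C=C(Br)C(Cl)O1 | intermediate
15 | (S)-1-(4-methoxyphenyl)ethanol | C[C@H](O)c1ccc(OC)cc1 | starting material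
16 | (5S)-4-bromo-5-[(1S)-1-(4-methoxyphenyl)ethoxy]furan-2(5H)-one | O=C1C=C(Br)[C@@H](O[C@@H](C)c2ccc(OC)cc2)O1 | intermediate
17 | 4-(tert-butyldimethylsilyloxy)-3-[(tert-butyldimethylsilyloxy)methyl]-2-{[4-methoxy-1-{(2S)-2-[(1S)-1-(4-methoxyphenyl)ethoxy]-5-oxo-2,5-dihydrofuran-3-yl}-2,4-dioxobutyl]oxy}-6-methylbenzoic acid (not isolated) | OC(=O)c1c(C)cc(O[Si](C)(C)C(C)(C)C)c(CO[Si](C)(C)C(C)(C)C)c1OC(C(=O)CC(=O)OC)C1=CC(=O)O[C@@H]1O[C@@H](C)c1ccc(OC)cc1 | intermediate
18 | 4-(tert-butyldimethylsilyloxy)-3-[(tert-butyldimethylsilyloxy)methyl]-2-({(3S)-5,7-dihydroxy-3-[(1S)-1-(4-methoxyphenyl)ethoxy]-1-oxo-1,3-dihydroisobenzofuran-4-yl}oxy)-6-methylbenzoic acid | OC(=O)c1c(C)cc(O[Si](C)(C)C(C)(C)C)c(CO[Si](C)(C)C(C)(C)C)c1Oc1c(O)cc(O)c2c1[C@@H](O[C@@H](C)c1ccc(OC)cc1)OC2=O | intermediate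
19 | 4-(tert-butyldimethylsilyloxy)-3-[(tert-butyldimethylsilyloxy)methyl]-2-({(3S)-5,7-dihydroxy-6-(hydroxymethyl)-3-[(1S)-1-(4-methoxyphenyl)ethoxy]-1-oxo-1,3-dihydroisobenzofuran-4-yl}oxy)-6-methylbenzoic acid | OC(=O)c1c(C)cc(O[Si](C)(C)C(C)(C)C)c(CO[Si](C)(C)C(C)(C)C)c1Oc1c(O)c(CO)c(O)c2c1[C@@H](O[C@@H](C)c1ccc(OC)cc1)OC2=O | intermediate
20 | depsidone acetal: ring A silyl ethers, ring B phenol and hydroxymethyl free, ring D (S)-acetal with the (1S)-1-(4-methoxyphenyl)ethyl group | Cc1cc(O[Si](C)(C)C(C)(C)C)c(CO[Si](C)(C)C(C)(C)C)c2c1C(=O)Oc1c(CO)c(O)c3c(c1O2)[C@@H](O[C@@H](C)c1ccc(OC)cc1)OC3=O | intermediate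
21 | depsidone acetal with all four hydroxyl groups as tert-butyldimethylsilyl ethers | Cc1cc(O[Si](C)(C)C(C)(C)C)c(CO[Si](C)(C)C(C)(C)C)c2c1C(=O)Oc1c(CO[Si](C)(C)C(C)(C)C)c(O[Si](C)(C)C(C)(C)C)c3c(c1O2)[C@@H](O[C@@H](C)c1ccc(OC)cc1)OC3=O | intermediate
22 | hemiketal of 21 at the auxiliary carbon (not isolated) | Cc1cc(O[Si](C)(C)C(C)(C)C)c(CO[Si](C)(C)C(C)(C)C)c2c1C(=O)Oc1c(CO[Si](C)(C)C(C)(C)C)c(O[Si](C)(C)C(C)(C)C)c3c(c1O2)[C@@H](OC(C)(O)c1ccc(OC)cc1)OC3=O | intermediate
23 | tetrakis(tert-butyldimethylsilyl)-protected (S)-lactol | Cc1cc(O[Si](C)(C)C(C)(C)C)c(CO[Si](C)(C)C(C)(C)C)c2c1C(=O)Oc1c(CO[Si](C)(C)C(C)(C)C)c(O[Si](C)(C)C(C)(C)C)c3c(c1O2)[C@@H](O)OC3=O | intermediate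
24 | target depsidone CNP0155661.1 with the (S)-lactol in ring D | Cc1cc(O)c(CO)c2c1C(=O)Oc1c(CO)c(O)c3c(c1O2)[C@@H](O)OC3=O | target

## Step count and least certain steps

Total: 16 steps. Longest linear sequence: 13 steps (steps 1–7, then 11–16); the butenolide branch (steps 8–10) joins at step 11.

Step 11 (key step). The acetal hydrogen of 16 sits at the γ-position of a butenolide, and its removal gives an aromatic 2-oxidofuran. Proton transfer from this position to the strongly basic trianion could therefore compete with conjugate addition, consuming both partners and eroding the C5 configuration. The sequence could also stall at 17, because the ester to be attacked belongs to a β-keto ester that prefers to sit as its enolate. Fallback without strong base: from 10, silylation with TMSOTf and Et3N in Et2O at 0 °C gives the trimethylsilyl ester 1-methoxy-1,3-bis(trimethylsilyloxy)-4-aryloxybuta-1,3-diene F1. Thermal [4+2] cycloaddition of F1 with 16 in toluene at 80–110 °C, with the nucleophilic diene terminus bonding to the bromine-bearing carbon, gives cycloadduct F2. On buffered aqueous work-up F2 loses HBr, methanol and its trimethylsilyl groups and rejoins the route at 18.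

Step 6. Self-condensation of 8 under base may outrun O-alkylation by the hindered, chelated phenoxide of 7, and silyl scrambling between phenoxides may occur. Fallback: from 7, alkylation with methyl (E)-4-bromo-3-methoxybut-2-enoate (K2CO3, acetone), a masked form of the electrophile with neither an acidic methylene nor a ketone, gives the enol ether F3. Hydrolysis of the enol ether with dilute aqueous HCl in THF returns to 9; a benzylic silyl ether lost there is put back as in step 5.

Step 12. The new salicyl alcohol may ionise to an o-quinone methide and bridge two molecules through a methylene group. The reaction may also be slow enough to call for stronger base, which would cleave the ring A aryl silyl ether or open the acetal lactone. Fallback: from 18, ring C is closed first with DCC to the depsidone phenol F4. Ortho-formylation of F4 with MgCl2, Et3N and paraformaldehyde (Casnati–Skattebøl conditions) gives salicylaldehyde F5, and reduction with NaBH4 at −20 °C returns to 20.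

Step 13. The activated acid may acylate the primary alcohol (nine-membered lactone or oligomers) in place of the phenol. Fallback: from 19, the primary alcohol is silylated selectively (TBSCl, imidazole, −20 °C; both phenols are flanked on both sides, and the silyl ester is hydrolysed on work-up) to acid F6. Lactonisation with DCC gives depsidone F7, and silylation of the remaining phenol rejoins the route at 21.

Step 15. Hydride abstraction may occur from the oxygen-flanked benzylic CH2 of the ring A silyloxymethyl group as well, and the desired abstraction may be slow because the ether oxygen belongs to an electron-poor acetal. Fallback: from 21, the same benzylic C–O bond is ionised by acid (2% TFA, Et3SiH, CH2Cl2, −20 °C) and the cation is reduced to 1-ethyl-4-methoxybenzene. This gives 23, and any partly desilylated material converges on 24 in step 16.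

Step 16. The free lactol may epimerise by ring–chain tautomerism during fluoride treatment and purification, with loss of enantiopurity. Fallback: from 21, the order is inverted. Desilylation with Et3N·3HF with the acetal still in place gives the configurationally locked tetrol F8, which can be purified at leisure. The lactol is then released in the final operation by brief acid ionisation of the auxiliary C–O bond (1–2% TFA, 1,3-dimethoxybenzene as cation trap, CH2Cl2, −20 °C), and 24 is isolated by precipitation without chromatography.

## Further compounds

F1 | step 11 | trimethylsilyl 4-(tert-butyldimethylsilyloxy)-3-[(tert-butyldimethylsilyloxy)methyl]-2-{[4-methoxy-2,4-bis(trimethylsilyloxy)buta-1,3-dien-1-yl]oxy}-6-methylbenzoate | C[Si](C)(C)OC(=O)c1c(C)cc(O[Si](C)(C)C(C)(C)C)c(CO[Si](C)(C)C(C)(C)C)c1OC=C(O[Si](C)(C)C)C=C(OC)O[Si](C)(C)C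
F2 | step 11 | [4+2] cycloadduct of F1 and 16 (7a-bromo-4-methoxy-4,6-bis(trimethylsilyloxy)-7-aryloxy tetrahydroisobenzofuranone acetal) | COC1(O[Si](C)(C)C)C=C(O[Si](C)(C)C)C(Oc3c(CO[Si](C)(C)C(C)(C)C)c(O[Si](C)(C)C(C)(C)C)cc(C)c3C(=O)O[Si](C)(C)C)C2(Br)[C@@H](O[C@@H](C)c4ccc(OC)cc4)OC(=O)C12
F3 | step 6 | benzyl 4-(tert-butyldimethylsilyloxy)-3-[(tert-butyldimethylsilyloxy)methyl]-2-{[(2E)-2,4-dimethoxy-4-oxobut-2-en-1-yl]oxy}-6-methylbenzoate | Cc1cc(O[Si](C)(C)C(C)(C)C)c(CO[Si](C)(C)C(C)(C)C)c(OC/C(OC)=C\C(=O)OC)c1C(=O)OCc1ccccc1
F4 | step 12 | depsidone acetal lacking the ring B hydroxymethyl group (ring B phenol free) | Cc1cc(O[Si](C)(C)C(C)(C)C)c(CO[Si](C)(C)C(C)(C)C)c2c1C(=O)Oc1cc(O)c3c(c1O2)[C@@H](O[C@@H](C)c1ccc(OC)cc1)OC3=O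
F5 | step 12 | ring B ortho-formyl derivative of F4 | Cc1cc(O[Si](C)(C)C(C)(C)C)c(CO[Si](C)(C)C(C)(C)C)c2c1C(=O)Oc1c(C=O)c(O)c3c(c1O2)[C@@H](O[C@@H](C)c1ccc(OC)cc1)OC3=O
F6 | step 13 | 19 with the ring B hydroxymethyl group as its tert-butyldimethylsilyl ether | OC(=O)c1c(C)cc(O[Si](C)(C)C(C)(C)C)c(CO[Si](C)(C)C(C)(C)C)c1Oc1c(O)c(CO[Si](C)(C)C(C)(C)C)c(O)c2c1[C@@H](O[C@@H](C)c1ccc(OC)cc1)OC2=O
F7 | step 13 | 20 with the ring B hydroxymethyl group as its tert-butyldimethylsilyl ether | Cc1cc(O[Si](C)(C)C(C)(C)C)c(CO[Si](C)(C)C(C)(C)C)c2c1C(=O)Oc1c(CO[Si](C)(C)C(C)(C)C)c(O)c3c(c1O2)[C@@H](O[C@@H](C)c1ccc(OC)cc1)OC3=O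
F0 | step 15 | none | none
F8 | step 16 | desilylated depsidone with the (1S)-1-(4-methoxyphenyl)ethyl acetal intact | Cc1cc(O)c(CO)c2c1C(=O)Oc1c(CO)c(O)c3c(c1O2)[C@@H](O[C@@H](C)c1ccc(OC)cc1)OC3=O
A1 | alternative 1 | depsidone with acetate, chloroacetate, methyl ether and acylal masks | Cc1cc(O)c(COC(C)=O)c2c1C(=O)Oc1c(COC(C)=O)c(OC)c(COC(=O)CCl)c(C(OC(C)=O)OC(C)=O)c1O2
A2 | alternative 1 | xanthone precursor of A1 | Cc1cc(O)c(COC(C)=O)c2c1C(=O)c1c(COC(C)=O)c(OC)c(COC(=O)CCl)c(C(OC(C)=O)OC(C)=O)c1O2
A3 | alternative 2 | benzyl 2-aryloxy-4-hydroxy-6-methylbenzoate diaryl ether | O=C(OCc1ccccc1)c1c(C)cc(O)cc1Oc1c(OCc2ccccc2)c(CO[Si](C)(C)C(C)(C)C)c(OCOC)c(C(=O)OC(C)(C)C)c1C(OC)OC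
A4 | alternative 2 | 3-acetyl-4-aryloxy-6-methyl-2H-pyran-2-one | CC(=O)C1=C(Oc2c(OCc3ccccc3)c(CO[Si](C)(C)C(C)(C)C)c(OCOC)c(C(=O)OC(C)(C)C)c2C(OC)OC)C=C(C)OC1=O
A5 | alternative 3 | silyl-protected target as its 2-nitrobenzyl lactol ether | Cc1cc(O[Si](C)(C)C(C)(C)C)c(CO[Si](C)(C)C(C)(C)C)c2c1C(=O)Oc1c(CO[Si](C)(C)C(C)(C)C)c(O[Si](C)(C)C(C)(C)C)c3c(c1O2)[C@@H](OCc1ccccc1[N+](=O)[O-])OC3=O
A6 | alternative 3 | silyl-protected depsidone with iodide and formyl group on ring B | Cc1cc(O[Si](C)(C)C(C)(C)C)c(CO[Si](C)(C)C(C)(C)C)c2c1C(=O)Oc1c(CO[Si](C)(C)C(C)(C)C)c(O[Si](C)(C)C(C)(C)C)c(I)c(C=O)c1O2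
A7 | alternative 3 | 2-nitrobenzyl alcohol | OCc1ccccc1[N+](=O)[O-]
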